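**Plan**

- The target is (2S,4S)-5,7-dimethoxy-8-prenylflavan-4-ol, with the C2 phenyl and C4 hydroxyl cis. Retrosynthesis first removes the hydrogens at C4 and at C2/C3 to reach a flat flavone, then cuts ring C at C4a–C4, C4–C3 and O1–C2.
- Enabling feature: C4 is a single carbonyl-level carbon between C4a of ring A and the C3–C2(Ph) pair, and O1 sits on the neighbouring ring A carbon C8a. Ring C is therefore an ortho-iodophenol plus CO plus phenylacetylene.
- Forward: ring A is bought as 3,5-dimethoxyphenol. Its MOM ether directs two ortho-lithiations that place prenyl (future C8) and iodine (future C4a) on either side of the oxygen that becomes O1.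
- Ring C then closes in one palladium-catalysed carbonylative coupling and cyclisation.
- Stereochemistry: C2 comes from a ligand-controlled copper hydride conjugate reduction; C4 comes from substrate-controlled hydride delivery trans to the C2 phenyl.

Key step: step 5

Assumption: the facial preference of the copper hydride/DTBM-SEGPHOS catalyst on the chromenone is taken to follow that on 3-substituted cyclohexenones, which assigns the (S)-ligand to the (2S) product; if the sense proved opposite, the (R)-ligand would be used with no other change.

**Route**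

Step 1
Reactants: 1 3,5-dimethoxyphenol
Product: 2 1,3-dimethoxy-5-(methoxymethoxy)benzene
Conditions: MOMCl, i-Pr2NEt, CH2Cl2, 0 °C to rt
Reagents that add atoms: chloromethyl methyl ether (MOMCl), COCCl
Why: O-alkylation of the phenol with the chloromethyl ether (MOM protection) should be clean, and the acetal is stable to butyllithium and a stronger ortho-director than methoxy.

Step 2
Reactants: 2 1,3-dimethoxy-5-(methoxymethoxy)benzene; 3 prenyl bromide (1-bromo-3-methylbut-2-ene)
Product: 5 1,5-dimethoxy-3-(methoxymethoxy)-2-(3-methylbut-2-en-1-yl)benzene, via aryllithium 4 (not isolated)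
Conditions: n-BuLi, THF, 0 °C; then CuBr·SMe2 (10 mol %), 3, −78 °C to rt
Reagents that add atoms: prenyl bromide 3, CC(C)=CCBr
Why: Directed ortho-metalation, in which lithium held by the acetal oxygens removes one of the two equivalent ring protons flanked by OMOM and OMe rather than the proton between the two methoxy groups, followed by copper-catalysed SN2 allylation of aryllithium 4 at the primary carbon of 3, should give the linear prenyl arene.

Step 3
Reactants: 5 1,5-dimethoxy-3-(methoxymethoxy)-2-(3-methylbut-2-en-1-yl)benzene
Product: 7 2-iodo-1,5-dimethoxy-3-(methoxymethoxy)-4-(3-methylbut-2-en-1-yl)benzene, via aryllithium 6 (not isolated)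
Conditions: n-BuLi, THF, −20 to 0 °C; then I2, THF, −78 °C; aq Na2S2O3
Reagents that add atoms: iodine, II
Why: A second directed ortho-metalation should take the only remaining proton flanked by OMOM and OMe (the ortho prenyl group turns the acetal chain toward it), and iodinolysis of aryllithium 6 at −78 °C is much faster than any addition of iodine to the trisubstituted alkene, so iodine lands on the carbon that becomes C4a.

Step 4
Reactants: 7 2-iodo-1,5-dimethoxy-3-(methoxymethoxy)-4-(3-methylbut-2-en-1-yl)benzene
Product: 8 2-iodo-3,5-dimethoxy-6-(3-methylbut-2-en-1-yl)phenol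
Conditions: conc. HCl (cat.), MeOH, rt
Reagents that add atoms: none
Why: Acid-catalysed acetal exchange with methanol (MOM cleavage) frees the phenol under conditions mild enough to spare the prenyl group from chroman formation and the electron-rich aryl iodide from protodeiodination.

Step 5
Reactants: 8 2-iodo-3,5-dimethoxy-6-(3-methylbut-2-en-1-yl)phenol; 9 phenylacetylene; 10 carbon monoxide
Product: 13 5,7-dimethoxy-8-(3-methylbut-2-en-1-yl)flavone, via ynone 11 (not isolated), via enaminone 12 (not isolated)
Conditions: PdCl2(PPh3)2 (5 mol %), CO (20 bar), 9 (1.5 equiv), Et2NH, 120 °C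
Reagents that add atoms: phenylacetylene 9, C#Cc1ccccc1; carbon monoxide 10, [C-]#[O+]
Why: PdCl2(PPh3)2 is reduced in diethylamine to zerovalent palladium, which inserts into the C–I bond of 8; CO insertion gives an aroylpalladium iodide that takes up the acetylide of 9 and reductively eliminates, forming C4a–C4 and C4–C3 in ynone 11 (a copper-free carbonylative Sonogashira coupling). Diethylamine then adds to the alkyne carbon bearing phenyl to give enaminone 12, and the ortho hydroxyl attacks that same carbon and expels the amine, forming O1–C2. The closest known reaction is the palladium-catalysed carbonylative annulation of ortho-iodophenols with terminal alkynes to flavones in a secondary amine. Ring C is the only ring closed, in a 6-endo mode: formally 6-endo-dig on 11, in practice 6-endo-trig addition–elimination on 12. No stereocenter is created, since the product is planar. The step needs CO insertion to precede alkynylation and a six- rather than five-membered closure (aurone): 20 bar of CO and the absence of copper should secure the first, the amine relay through 12, in which only C2 is electrophilic, the second, and the position of iodine fixes C4a so that the prenyl group ends at C8.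

Step 6
Reactants: 13 5,7-dimethoxy-8-(3-methylbut-2-en-1-yl)flavone
Product: 14 (2S)-5,7-dimethoxy-8-(3-methylbut-2-en-1-yl)flavanone
Conditions: Cu(OAc)2·H2O (5 mol %), (S)-DTBM-SEGPHOS (5.5 mol %), (EtO)2MeSiH, t-BuOH, toluene, 0 °C to rt
Reagents that add atoms: none
Why: Asymmetric copper hydride conjugate reduction (1,4-hydrosilylation), as known for chromones, should deliver hydride to the Re face of C2 under control of the (S)-bisphosphine to set (2S), with t-BuOH protonating the copper enolate at C3 and the isolated prenyl alkene inert to copper hydride.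

Step 7
Reactants: 14 (2S)-5,7-dimethoxy-8-(3-methylbut-2-en-1-yl)flavanone
Product: 15 (2S,4S)-5,7-dimethoxy-8-(3-methylbut-2-en-1-yl)flavan-4-ol
Conditions: NaBH4, MeOH/THF, −10 to 0 °C; aq NaHCO3
Reagents that add atoms: none
Why: Substrate-controlled borohydride reduction of a flavanone: in the half-chair with the C2 phenyl pseudo-equatorial, hydride attacks C4 axially from the face carrying H2, which places the new hydroxyl cis to the phenyl, that is (4S) from (2S), and the cold, buffered procedure should avoid base-induced ring opening at C2 and acid ionisation at C4.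

**Compound list**

1 | 3,5-dimethoxyphenol | COc1cc(O)cc(OC)c1 | starting material
2 | 1,3-dimethoxy-5-(methoxymethoxy)benzene | COCOc1cc(OC)cc(OC)c1 | intermediate
3 | prenyl bromide (1-bromo-3-methylbut-2-ene) | CC(C)=CCBr | starting material
4 | [2,4-dimethoxy-6-(methoxymethoxy)phenyl]lithium | COCOc1cc(OC)cc(OC)c1[Li] | intermediate (not isolated)
5 | 1,5-dimethoxy-3-(methoxymethoxy)-2-(3-methylbut-2-en-1-yl)benzene | COCOc1cc(OC)cc(OC)c1CC=C(C)C | intermediate
6 | [2,4-dimethoxy-6-(methoxymethoxy)-5-(3-methylbut-2-en-1-yl)phenyl]lithium | COCOc1c([Li])c(OC)cc(OC)c1CC=C(C)C | intermediate (not isolated)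
7 | 2-iodo-1,5-dimethoxy-3-(methoxymethoxy)-4-(3-methylbut-2-en-1-yl)benzene | COCOc1c(I)c(OC)cc(OC)c1CC=C(C)C | intermediate
8 | 2-iodo-3,5-dimethoxy-6-(3-methylbut-2-en-1-yl)phenol | Oc1c(I)c(OC)cc(OC)c1CC=C(C)C | intermediate
9 | phenylacetylene | C#Cc1ccccc1 | starting material
10 | carbon monoxide | [C-]#[O+] | starting material
11 | 1-[2-hydroxy-4,6-dimethoxy-3-(3-methylbut-2-en-1-yl)phenyl]-3-phenylprop-2-yn-1-one | COc1cc(OC)c(C(=O)C#Cc2ccccc2)c(O)c1CC=C(C)C | intermediate (not isolated)
12 | (E)-3-(diethylamino)-1-[2-hydroxy-4,6-dimethoxy-3-(3-methylbut-2-en-1-yl)phenyl]-3-phenylprop-2-en-1-one | CCN(CC)/C(c1ccccc1)=C/C(=O)c1c(OC)cc(OC)c(CC=C(C)C)c1O | intermediate (not isolated)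
13 | 5,7-dimethoxy-8-(3-methylbut-2-en-1-yl)-2-phenyl-4H-chromen-4-one (5,7-dimethoxy-8-prenylflavone) | COc1cc(OC)c2c(c1CC=C(C)C)oc(-c1ccccc1)cc2=O | intermediate
14 | (2S)-5,7-dimethoxy-8-(3-methylbut-2-en-1-yl)-2-phenylchroman-4-one | COc1cc(OC)c2c(c1CC=C(C)C)O[C@H](c1ccccc1)CC2=O | intermediate
15 | (2S,4S)-5,7-dimethoxy-8-(3-methylbut-2-en-1-yl)-2-phenylchroman-4-ol (2,4-cis) | COc1cc(OC)c2c(c1CC=C(C)C)O[C@H](c1ccccc1)C[C@@H]2O | target

**Step count**

Total steps: 7. Longest linear sequence: 7 steps (from 1 to 15).

**Steps most likely to fail**

Step 6. Hydride transfer to the electron-rich, doubly β-substituted vinylogous ester may be slow, and the C2 configuration may erode through reversible retro-oxa-Michael opening of the enolate. The fallback sets out from 13 and returns at 15; C2 is formed without control and both centres are then sorted in one resolution. Conjugate reduction of 13 with LiBH(s-Bu)3 in THF at −78 °C should give racemic 5,7-dimethoxy-8-(3-methylbut-2-en-1-yl)flavanone F6. Asymmetric transfer hydrogenation with RuCl(p-cymene)[(S,S)-TsDPEN] and HCO2H/Et3N, run as a kinetic resolution, should reduce the (2S) enantiomer faster to the cis alcohol 15. It leaves (2R)-5,7-dimethoxy-8-(3-methylbut-2-en-1-yl)flavanone F7, which is separated and can be racemised with base for another cycle. Step 7 is then not needed.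

Step 3. The base may remove a benzylic–allylic proton of the prenyl CH2 (lateral metalation) or the ring proton between the two methoxy groups, so that iodine enters at the wrong carbon. The fallback sets out from 2 and returns at 8; the two substituents are introduced in the opposite order so that no prenyl arene is lithiated. Lithiation of 2 as in step 2 (aryllithium 4) and an I2 quench should give 2-iodo-1,5-dimethoxy-3-(methoxymethoxy)benzene F1. HCl in MeOH then frees 2-iodo-3,5-dimethoxyphenol F2. NaH in toluene converts this into sodium 2-iodo-3,5-dimethoxyphenoxide F3, whose tight ion pair in the non-polar solvent should be C-allylated by prenyl bromide 3 at the only free ortho carbon, giving iodophenol 8.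

Step 5. Alkynylation of the hindered, electron-rich arylpalladium may outrun CO insertion (leading to the 2-arylbenzofuran), or the aroylpalladium may be captured by diethylamine as the amide. The fallback sets out from 5 and returns at 13; the carbonyl carbon is brought in already attached to the alkyne. Aryllithium 6, generated from 5 as in step 3, is acylated with N-methoxy-N-methyl-3-phenylprop-2-ynamide (Weinreb ketone synthesis) to give 1-[2,4-dimethoxy-6-(methoxymethoxy)-5-(3-methylbut-2-en-1-yl)phenyl]-3-phenylprop-2-yn-1-one F4. Et2NH in EtOH at rt adds to the ynone to give (E)-3-(diethylamino)-1-[2,4-dimethoxy-6-(methoxymethoxy)-5-(3-methylbut-2-en-1-yl)phenyl]-3-phenylprop-2-en-1-one F5. HCl in MeOH then removes the MOM group, and the freed phenol closes ring C by addition–elimination with loss of diethylamine, giving flavone 13.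

**Further compounds**

F1 | step 3 | 2-iodo-1,5-dimethoxy-3-(methoxymethoxy)benzene | COCOc1cc(OC)cc(OC)c1I
F2 | step 3 | 2-iodo-3,5-dimethoxyphenol | Oc1cc(OC)cc(OC)c1I
F3 | step 3 | sodium 2-iodo-3,5-dimethoxyphenoxide | [Na+].[O-]c1cc(OC)cc(OC)c1I
F4 | step 5 | 1-[2,4-dimethoxy-6-(methoxymethoxy)-5-(3-methylbut-2-en-1-yl)phenyl]-3-phenylprop-2-yn-1-one | COCOc1c(C(=O)C#Cc2ccccc2)c(OC)cc(OC)c1CC=C(C)C
F5 | step 5 | (E)-3-(diethylamino)-1-[2,4-dimethoxy-6-(methoxymethoxy)-5-(3-methylbut-2-en-1-yl)phenyl]-3-phenylprop-2-en-1-one | CCN(CC)/C(c1ccccc1)=C/C(=O)c1c(OC)cc(OC)c(CC=C(C)C)c1OCOC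
F6 | step 6 | racemic 5,7-dimethoxy-8-(3-methylbut-2-en-1-yl)-2-phenylchroman-4-one | COc1cc(OC)c2c(c1CC=C(C)C)OC(c1ccccc1)CC2=O
F7 | step 6 | (2R)-5,7-dimethoxy-8-(3-methylbut-2-en-1-yl)-2-phenylchroman-4-one | COc1cc(OC)c2c(c1CC=C(C)C)O[C@@H](c1ccccc1)CC2=O
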